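**Strategy.** The route rests on cutting the bond between the exocyclic acyloxymethyl carbon and C3 of the oxolane ring. The key step exploits two features: the cis-1,3 relation between that carbon and the C4 hydroxyl oxygen, and the benzylic C2 that also carries the ring oxygen O1. A (bromomethyl)dimethylsilyl group on the C4 oxygen of an (S)-5-aryl-2,3-dihydrofuran-3-ol cyclises by 5-exo radical addition to C3, and the resulting C2 radical takes up hydrogen on the convex face. One operation thus forms the C–C bond and sets C3 and C2 from C4, giving the all-cis ring. Oxidative removal of silicon and veratroylation of the primary alcohol complete the synthesis.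

Key step: step 4

Assumption: ethyl (tert-butyldimethylsilyloxy)acetate and (bromomethyl)chlorodimethylsilane are taken as commercial; in the oxazaborolidine reduction the alkenyl arm of the furanone is taken to act as the large group, as in other conjugated enones.

Step 1
Reactants: 1 3',4'-dimethoxyacetophenone; 2 ethyl 2-[(tert-butyldimethylsilyl)oxy]acetate
Product: 5 5-(3,4-dimethoxyphenyl)furan-3(2H)-one, via silyloxy diketone 3 (not isolated), via hydroxy diketone 4 (not isolated)
Conditions: LiN(SiMe3)2 (2.2 equiv), THF, −78 °C, then 2, −78 to 0 °C; then 3 M aq HCl, 23 °C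
Reagents that add atoms: none
Why: Crossed Claisen condensation of the ketone lithium enolate with the α-silyloxy ester should give the 1,3-diketone, and aqueous acid then removes the silyl group and closes the ring by hemiketalisation and dehydration (acid-promoted cyclodehydration of an α'-hydroxy-1,3-diketone to a 3(2H)-furanone); no stereocenter is formed.

Step 2
Reactants: 5 5-(3,4-dimethoxyphenyl)furan-3(2H)-one
Product: 6 (3S)-5-(3,4-dimethoxyphenyl)-2,3-dihydrofuran-3-ol
Conditions: (S)-Me-CBS [(S)-1-methyl-3,3-diphenyltetrahydro-1H,3H-pyrrolo[1,2-c][1,3,2]oxazaborole] (0.2 equiv), catecholborane (1.5 equiv), toluene, −78 to −40 °C; MeOH quench, cold aq NaOH/NaHCO3 wash, no acid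
Reagents that add atoms: none
Why: Corey–Bakshi–Shibata reduction of a cyclic β-alkoxy enone (1,2-reduction, as in the preparation of glycals from dihydropyranones) should deliver hydride to the face fixed by the catalyst with the alkenyl arm as the large group, setting the carbinol carbon as S; the base-only work-up avoids loss of water to the 2-arylfuran.

Step 3
Reactants: 6 (3S)-5-(3,4-dimethoxyphenyl)-2,3-dihydrofuran-3-ol; 7 (bromomethyl)chlorodimethylsilane
Product: 8 (S)-(bromomethyl){[5-(3,4-dimethoxyphenyl)-2,3-dihydrofuran-3-yl]oxy}dimethylsilane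
Conditions: Et3N (1.5 equiv), 4-(dimethylamino)pyridine (0.05 equiv), CH2Cl2, 0 °C; hexane, filtration, crude used at once
Reagents that add atoms: none
Why: Standard O-silylation of a secondary alcohol with a chlorosilane under amine base installs the temporary silicon tether that carries the future exocyclic carbon, without touching the stereocenter and in a medium that protects the acid-labile enol ether.

Step 4
Reactants: 8 (S)-(bromomethyl){[5-(3,4-dimethoxyphenyl)-2,3-dihydrofuran-3-yl]oxy}dimethylsilane
Product: 9 (3aS,4S,6aS)-4-(3,4-dimethoxyphenyl)-2,2-dimethylhexahydrofuro[3,4-d][1,2]oxasilole (cis-fused, aryl cis to the CH2 and O substituents of the oxolane ring)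
Conditions: Bu3SnH (1.3 equiv) and AIBN (0.1 equiv) by syringe pump, degassed benzene (0.01 M), 80 °C
Reagents that add atoms: none
Why: Tributyltin radical abstracts bromine to give the silicon-bound primary radical, which adds 5-exo-trig to C3 of the enol ether and forms the exocyclic CH2–C3 bond, leaving a tertiary benzylic, oxygen-stabilised radical at C2 that is quenched by hydrogen-atom transfer from Bu3SnH. The closest known reaction type is the Nishiyama–Stork silicon-tethered radical cyclisation of (bromomethyl)dimethylsilyl ethers of allylic alcohols. The one ring closed, the 1-oxa-2-silacyclopentane, forms in the 5-exo-trig mode and can only be cis-fused to the five-membered ring, so the S centre at C4 places the new CH2 on the face of the C4 oxygen and sets C3. The C2 centre is set by substrate control: the stannane should approach the planar C2 radical on the convex face, anti to the new C3–CH2 bond, which places the aryl group on the face of the CH2 and O substituents (all-cis). The step needs 5-exo over 6-endo closure and one face at C2; the first is secured because attack at C3 gives the stabilised radical while C2 is fully substituted, the second by the cis-fused bicycle. High dilution and slow stannane addition keep direct reduction of the C–Br bond from competing.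

Step 5
Reactants: 9 (3aS,4S,6aS)-4-(3,4-dimethoxyphenyl)-2,2-dimethylhexahydrofuro[3,4-d][1,2]oxasilole
Product: 10 (3S,4R,5S)-5-(3,4-dimethoxyphenyl)-4-(hydroxymethyl)oxolan-3-ol
Conditions: 30% H2O2 (10 equiv), KF (4 equiv), KHCO3 (2 equiv), THF/MeOH 1:1, 23 °C
Reagents that add atoms: hydrogen peroxide, OO
Why: Tamao–Kumada oxidation: fluoride-activated peroxide attacks the alkoxysilane, the C–Si bond is replaced by C–O at the non-stereogenic CH2 and the Si–O bonds are hydrolysed, releasing the cis-1,3-diol with all three ring stereocenters untouched.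

Step 6
Reactants: 10 (3S,4R,5S)-5-(3,4-dimethoxyphenyl)-4-(hydroxymethyl)oxolan-3-ol; 11 3,4-dimethoxybenzoyl chloride
Product: 12 [(2S,3R,4S)-2-(3,4-dimethoxyphenyl)-4-hydroxyoxolan-3-yl]methyl 3,4-dimethoxybenzoate (CNP0317486.2)
Conditions: 11 (1.05 equiv), 2,4,6-collidine (2 equiv), CH2Cl2, −40 to 0 °C
Reagents that add atoms: none
Why: Nucleophilic acyl substitution with an acid chloride and collidine at low temperature should acylate the primary hydroxyl in preference to the hindered secondary one, and any secondary ester should equilibrate to the primary ester across the cis-1,3-diol; no stereocenter is affected.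

**Compound list**

1 | 3',4'-dimethoxyacetophenone | CC(=O)c1ccc(OC)c(OC)c1 | starting material
2 | ethyl 2-[(tert-butyldimethylsilyl)oxy]acetate | CCOC(=O)CO[Si](C)(C)C(C)(C)C | starting material
3 | 4-[(tert-butyldimethylsilyl)oxy]-1-(3,4-dimethoxyphenyl)butane-1,3-dione | COc1ccc(C(=O)CC(=O)CO[Si](C)(C)C(C)(C)C)cc1OC | intermediate
4 | 1-(3,4-dimethoxyphenyl)-4-hydroxybutane-1,3-dione | COc1ccc(C(=O)CC(=O)CO)cc1OC | intermediate
5 | 5-(3,4-dimethoxyphenyl)furan-3(2H)-one | COc1ccc(C2=CC(=O)CO2)cc1OC | intermediate
6 | (3S)-5-(3,4-dimethoxyphenyl)-2,3-dihydrofuran-3-ol | O[C@@H]1COC(c2ccc(OC)c(OC)c2)=C1 | intermediate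
7 | (bromomethyl)chlorodimethylsilane | C[Si](C)(Cl)CBr | starting material
8 | (S)-(bromomethyl){[5-(3,4-dimethoxyphenyl)-2,3-dihydrofuran-3-yl]oxy}dimethylsilane | BrC[Si](C)(C)O[C@@H]1COC(c2ccc(OC)c(OC)c2)=C1 | intermediate
9 | (3aS,4S,6aS)-4-(3,4-dimethoxyphenyl)-2,2-dimethylhexahydrofuro[3,4-d][1,2]oxasilole | C[Si]1(C)C[C@@H]2[C@H](O1)CO[C@@H]2c3ccc(OC)c(OC)c3 | intermediate
10 | (3S,4R,5S)-5-(3,4-dimethoxyphenyl)-4-(hydroxymethyl)oxolan-3-ol | OC[C@@H]1[C@H](O)CO[C@@H]1c1ccc(OC)c(OC)c1 | intermediate
11 | 3,4-dimethoxybenzoyl chloride | COc1ccc(C(Cl)=O)cc1OC | starting material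
12 | [(2S,3R,4S)-2-(3,4-dimethoxyphenyl)-4-hydroxyoxolan-3-yl]methyl 3,4-dimethoxybenzoate | COc1ccc(C(=O)OC[C@@H]2[C@H](O)CO[C@@H]2c2ccc(OC)c(OC)c2)cc1OC | target

**Total step count:** 6. **Longest linear sequence:** 6 steps (1 → 5 → 6 → 8 → 9 → 10 → 12).

**Steps most likely to fail**

Step 4. What may go wrong: hydrogen-atom transfer to the C2 radical from the concave face, giving the wrong configuration at C2, or thermal loss of the silyloxy group with aromatisation before the radical closes. The fallback sets out from 5 and comes back at 10; it makes the same CH2–C3 bond by cross-coupling and the ring stereocenters by hydrogenation. Ketone 5 is brominated at the α-carbon of the vinylogous ester (NBS, CH2Cl2, 0 °C) to 4-bromo-5-(3,4-dimethoxyphenyl)furan-3(2H)-one F1. Stille coupling with (tributylstannyl)methanol (Pd(PPh3)4, dioxane, 90 °C) should give 5-(3,4-dimethoxyphenyl)-4-(hydroxymethyl)furan-3(2H)-one F2. Oxazaborolidine reduction as in step 2, now on an α-substituted enone, should give (3S)-5-(3,4-dimethoxyphenyl)-4-(hydroxymethyl)-2,3-dihydrofuran-3-ol F3, which is silylated at once (TBSCl, imidazole, DMF) to the bis(tert-butyldimethylsilyl) ether F4. Hydrogenation over Rh/Al2O3 (H2, EtOAc, trace Et3N) should add both hydrogens cis, on the face opposite the C4 silyloxy group, to give the all-cis bis-silyl ether F5. Bu4NF in THF then releases diol 10.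

Step 2. What may go wrong: insufficient enantioselectivity on a ketone whose two arms differ little in size, or dehydration of the allylic alcohol to the furan during isolation. The fallback sets out from 5 and comes back at 6; it replaces asymmetric reduction by resolution. Luche reduction (NaBH4, CeCl3·7H2O, MeOH, −40 °C) gives racemic 5-(3,4-dimethoxyphenyl)-2,3-dihydrofuran-3-ol F6. Lipase-catalysed acylation (Candida antarctica lipase B, vinyl acetate, iPr2O with a trace of Et3N) should convert the S enantiomer faster, by the Kazlauskas rule with the alkenyl arm as the large group, into (3S)-5-(3,4-dimethoxyphenyl)-2,3-dihydrofuran-3-yl acetate F7. After separation from the unreacted R alcohol, methanolysis (K2CO3, MeOH, 0 °C) returns 6.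

Step 6. What may go wrong: acylation of both hydroxyls or of the secondary one in the crowded all-cis diol. The fallback sets out from 10 and comes back at 12; it replaces kinetic discrimination by tin-template activation. Diol 10 is heated with Bu2SnO in toluene with removal of water to form the cyclic dibutylstannylene acetal F8. Addition of 11 at 0 °C should acylate the primary oxygen of the tin acetal, and aqueous work-up gives 12.

**Further compounds**

F1 | step 4 | 4-bromo-5-(3,4-dimethoxyphenyl)furan-3(2H)-one | COc1ccc(C2=C(Br)C(=O)CO2)cc1OC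
F2 | step 4 | 5-(3,4-dimethoxyphenyl)-4-(hydroxymethyl)furan-3(2H)-one | COc1ccc(C2=C(CO)C(=O)CO2)cc1OC
F3 | step 4 | (3S)-5-(3,4-dimethoxyphenyl)-4-(hydroxymethyl)-2,3-dihydrofuran-3-ol | O[C@@H]1COC(c2ccc(OC)c(OC)c2)=C1CO
F4 | step 4 | (3S)-3-[(tert-butyldimethylsilyl)oxy]-4-{[(tert-butyldimethylsilyl)oxy]methyl}-5-(3,4-dimethoxyphenyl)-2,3-dihydrofuran | CC(C)(C)[Si](C)(C)O[C@@H]1COC(c2ccc(OC)c(OC)c2)=C1CO[Si](C)(C)C(C)(C)C
F5 | step 4 | (2S,3S,4S)-4-[(tert-butyldimethylsilyl)oxy]-3-{[(tert-butyldimethylsilyl)oxy]methyl}-2-(3,4-dimethoxyphenyl)oxolane | CC(C)(C)[Si](C)(C)OC[C@@H]1[C@H](O[Si](C)(C)C(C)(C)C)CO[C@@H]1c1ccc(OC)c(OC)c1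
F6 | step 2 | racemic 5-(3,4-dimethoxyphenyl)-2,3-dihydrofuran-3-ol | OC1COC(c2ccc(OC)c(OC)c2)=C1
F7 | step 2 | (3S)-5-(3,4-dimethoxyphenyl)-2,3-dihydrofuran-3-yl acetate | CC(=O)O[C@@H]1COC(c2ccc(OC)c(OC)c2)=C1
F8 | step 6 | cyclic dibutylstannylene acetal of diol 10 | CCCC[Sn]1(CCCC)OC[C@@H]2[C@H](O1)CO[C@@H]2c3ccc(OC)c(OC)c3
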